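Readings and results come from a simulation for substances that don't exist, and the scatter is random.

| flask | substrate | reagent | remark | time |
|---|---|---|---|---|
| eta | 0.10 M | 0.67 equiv | run made earlier |  |
| gamma | 0.10 M | 1.5 equiv | run made earlier |  |
| zeta | 0.15 M | 1 equiv | run made earlier |  |
| flask | 0.10 M | 1.00 equiv |  | 50 min |

| run | time / min | substrate / % | target / % | isomer of the product / % |
|---|---|---|---|---|
| eta | 6.00 | 58.7 | 18.1 | 21.5 |
| eta | 12.0 | 61.0 | 15.6 | 23.5 |
| eta | 15.0 | 62.2 | 15.1 | 23.6 |
| eta | 25.0 | 65.0 | 12.3 | 20.8 |
| eta | 30.0 | 66.4 | 13.6 | 20.0 |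
| eta | 40.0 | 68.7 | 12.5 | 18.4 |
| gamma | 3.00 | 35.3 | 32.8 | 31.5 |
| gamma | 5.00 | 38.1 | 28.5 | 34.1 |
| gamma | 8.00 | 40.9 | 23.9 | 34.3 |
| gamma | 12.0 | 46.2 | 21.2 | 32.6 |
| gamma | 15.0 | 48.1 | 20.6 | 31.1 |
| gamma | 25.0 | 54.4 | 18.7 | 27.3 |
| gamma | 40.0 | 61.1 | 14.1 | 21.6 |
| zeta | 4.00 | 42.8 | 27.7 | 30.8 |
| zeta | 10.0 | 47.6 | 21.7 | 31.4 |
| zeta | 20.0 | 53.1 | 18.7 | 28.0 |
| zeta | 30.0 | 56.7 | 17.4 | 24.6 |
| zeta | 40.0 | 61.1 | 16.3 | 22.6 |

(scatter of a reading: 0.5 percentage points)

- the reaction counts as stopped when no species that holds the substrate changes by six tenths of a point or more over the second half of the time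

- which holds at 50 min: what has brought the reaction to rest, or that it has not come to rest (forward and back rates have come level / it is still moving / all of the substrate has reacted / the reagent has run out first)
- share of the substrate used up at 50 min
- target at 50 min, in percent of the substrate charged
- isomer of the product at 50 min, in percent of the substrate charged
- amount of target if the flask were left three thousand times as long, in percent of the substrate charged

Time does one thing in these runs once the opening minutes are over: the substrate climbs back, while substrate, target and isomer still sum to about the charge. I read this as a rapid pre-equilibrium, in which the pool of target plus isomer, taken over substrate, goes with the free reagent, so free reagent is the concentration to follow. Let r be substrate over pool. If free reagent is lost by a square law, r, which goes as its inverse, climbs on a straight line. In eta, r reads 1.48 at 6.00 min and 2.22 at 40.0 min, which gives a release slope g = 0.0218 min⁻¹.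

I reach the flask's r in two ways. First, I extend eta and gamma along g and interpolate straight in equivalents, which gives r = 2.24, a pool of 30.9%. Second, I use zeta, which has the flask's equivalents. Under a square law the free fraction of the charge goes roughly with concentration times time, so the flask at 50 min matches zeta at 33.3 min. Stepping back along g from zeta's last reading and scaling by the concentration ratio, 1.50, gives r = 2.14, a pool of 31.9%. The two nearly agree. The first, though, assumes r is straight in the charge, which a square law does not give, so I keep the second. With eta's last isomer-to-target ratio, 1.47, that means target 12.9% and isomer 19.0%. The line shows no plateau, so I expect the pool to keep shrinking.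

The forecast says it is still moving, with 32% used up, target 13%, isomer 19% and finally 0%: “the reagent is gone and target tends to zero”.

The flask gives: it is still moving, 33.3% used up, target 13.2%, isomer 19.4%, finally 0%.

    substrate + reagent ⇌ isomer of the product (K = 24.7 M⁻¹, k = 0.0906 M⁻¹ s⁻¹)
    substrate → decomposition product (k = 3.94 × 10⁻⁶ s⁻¹)
    substrate + reagent ⇌ target (K = 17.2 M⁻¹, k = 0.189 M⁻¹ s⁻¹)
    2 reagent → homo dimer (k = 0.0233 M⁻¹ s⁻¹)

The flask is not at rest: its substrate rises 7.6 percentage points over the second half of the time. Its r stands at 2.05, and g carries that to 11.9 at 500 min, a pool of 7.75%. The computed flask then holds target 3.58% and isomer 5.16%, a pool of 8.74%, with 9.17% decomposition product and conversion down to 17.9%.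

On the neighbour with 0.250 equiv of reagent, I start r from 3.00, the value with its whole charge bound, and eta's g, taken over unchanged, gives an estimate of 4.09 at 50 min, a pool of 19.6%. The computed neighbour has r = 5.12 and a pool of 16.2%.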